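**Retrosynthetic overview**

1. Feature: with germacrane numbering, the ten-membered ring C1–C10 carries the C1=C10 alkene and the C14 methyl ester on C10 between oxygenated C9 and C2. This is exactly the two carbons plus ester that methyl propiolate inserts between a ketone carbon (C9) and its α-carbon (C2) of an eight-membered ring (C2–C9).
2. Key disconnection: C1–C2 and C9–C10 are made by (2+2) addition of the pyrrolidine enamine of a lactone-fused cyclooct-4-enone to methyl propiolate; 4π opening of the cyclobutene cuts the temporary C2–C9 bond (8 → 10).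
3. Cyclooctenone: ring-closing metathesis at C4=C5; C2–C3 by aldol of a methyl ketone with methacrolein; C8/C9 from an ynone (asymmetric transfer hydrogenation, alkyne hydration); C6/C7 and the γ-lactone from an Evans aldol of a succinate imide with acrolein.
4. After the expansion: lactone α-methylenation, hydrolysis with loss of the C3 methoxy group to the 9-oxo trienoate, C9 reduction and acetylation, C4–C5 epoxidation, C8 esterification with (2S,3S)-epoxyangelic acid (Sharpless route), and last the C2–C3 epoxidation.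
5. Ring order: γ-lactone → eight-membered carbocycle → ten-membered carbocycle (by enlargement) → 4,5-oxirane → 2,3-oxirane.

Key step: step 13

Remark: germacrane numbering is used throughout (C11–C13 lactone carbons, C14 ester carbon, C15 methyl). The aldol of step 9 is taken to give both C3 epimers, so C3 is left unspecified in the SMILES of 16–27; this centre becomes trigonal in step 15.

**Route**

Step 1
Reactants: 1 (S)-4-benzyl-2-oxazolidinone; 2 methyl 4-chloro-4-oxobutanoate
Product: 3 methyl 4-[(4S)-4-benzyl-2-oxooxazolidin-3-yl]-4-oxobutanoate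
Conditions: n-BuLi, THF, −78 °C; then 2, −78 → 0 °C
Reagents that add atoms: none
Why: N-acylation of the lithiated oxazolidinone by the acid chloride (Evans imide formation) is fast at −78 °C and leaves the methyl ester untouched.

Step 2
Reactants: 3 imide; 4 acrolein
Product: 6 (4S)-4-benzyl-3-[(2R,3S)-5-oxo-2-vinyltetrahydrofuran-3-carbonyl]oxazolidin-2-one (2,3-trans lactone), via aldol adduct 5 (not isolated)
Conditions: Bu2BOTf, i-Pr2NEt, CH2Cl2, −78 → 0 °C; 4, −78 → 0 °C; pH 7 buffer, MeOH, 30% H2O2, 0 °C; then TsOH·H2O (cat.), CH2Cl2, 23 °C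
Reagents that add atoms: none
Why: Evans syn aldol through the Z boron enolate and a chair transition state, in which the (S)-benzyl auxiliary sets C7 and C6 (2S,3R in 5), followed by acid-catalysed lactonisation of the C6 hydroxyl onto the methyl ester, which should give the 6,7-trans γ-lactone.

Step 3
Reactants: 6 lactone imide
Product: 7 (2R,3S)-5-oxo-2-vinyltetrahydrofuran-3-carboxylic acid
Conditions: LiOH, 30% H2O2, THF–H2O, 0 °C; Na2SO3; 1 M HCl to pH 2
Reagents that add atoms: hydrogen peroxide OO and lithium hydroxide [Li+].[OH-] (as LiOOH, source of the carboxyl OH)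
Why: Hydroperoxide cleaves the exocyclic imide carbonyl selectively (Evans auxiliary removal), and any lactone that opens should reclose on acidification because only the γ-lactone can form.

Step 4
Reactants: 7 lactone acid
Product: 8 (2R,3S)-N-methoxy-N-methyl-5-oxo-2-vinyltetrahydrofuran-3-carboxamide
Conditions: MeNHOMe·HCl, EDC·HCl, N-methylmorpholine, CH2Cl2, 0 → 23 °C
Reagents that add atoms: N,O-dimethylhydroxylamine hydrochloride CNOC.Cl
Why: Carbodiimide amidation with a weak amine base gives the Weinreb amide without epimerising C7 or opening the β-acyloxy system.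

Step 5
Reactants: 8 Weinreb amide; 9 ethynyltrimethylsilane
Product: 10 (4S,5R)-4-[3-(trimethylsilyl)prop-2-ynoyl]-5-vinyldihydrofuran-2(3H)-one
Conditions: 9, EtMgBr, THF, 0 → 23 °C; then 8, −20 → 0 °C; aq. NH4Cl
Reagents that add atoms: none
Why: Weinreb ketone synthesis, in which the alkynyl Grignard reagent adds once to give a stable magnesium chelate that releases the base-sensitive β-acyloxy ynone only on the acidic quench, while the weakly nucleophilic alkynylmagnesium reagent should leave the γ-lactone alone at 0 °C.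

Step 6
Reactants: 10 ynone
Product: 11 (4R,5R)-4-[(1S)-1-hydroxy-3-(trimethylsilyl)prop-2-yn-1-yl]-5-vinyldihydrofuran-2(3H)-one
Conditions: Ru[(S,S)-TsDPEN](p-cymene) (1 mol %), i-PrOH, 23 °C
Reagents that add atoms: none
Why: Noyori asymmetric transfer hydrogenation of ynones is catalyst-controlled, the (S,S)-TsDPEN ruthenium amide giving the (S)-propargylic alcohol at C8, which is also the sense of Felkin–Anh hydride addition anti to C6.

Step 7
Reactants: 11 propargylic alcohol
Product: 12 (4S,5R)-4-[(1S)-1-(tert-butyldimethylsilyloxy)-3-(trimethylsilyl)prop-2-yn-1-yl]-5-vinyldihydrofuran-2(3H)-one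
Conditions: TBSOTf, 2,6-lutidine, CH2Cl2, −78 °C
Reagents that add atoms: tert-butyldimethylsilyl triflate CC(C)(C)[Si](C)(C)OS(=O)(=O)C(F)(F)F
Why: Silylation with the silyl triflate and a hindered pyridine is fast at low temperature and caps the C8 hydroxyl before it can translactonise onto C12.

Step 8
Reactants: 12 silyl ether
Product: 14 (4S,5R)-4-[(1S)-1-(tert-butyldimethylsilyloxy)-2-oxopropyl]-5-vinyldihydrofuran-2(3H)-one, via terminal alkyne 13 (not isolated)
Conditions: Bu4NF, AcOH, THF, 0 °C; then Ph3PAuNTf2 (2 mol %), H2O, 1,4-dioxane, 60 °C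
Reagents that add atoms: water O
Why: Buffered fluoride cleaves the alkynyl C–Si bond much faster than the secondary O–Si bond, and gold-catalysed Markovnikov hydration of the terminal alkyne then gives the methyl ketone (C9 carbonyl, C2 methyl).

Step 9
Reactants: 14 methyl ketone; 15 methacrolein
Product: 16 (4S,5R)-4-[(1S)-1-(tert-butyldimethylsilyloxy)-4-hydroxy-5-methyl-2-oxohex-5-en-1-yl]-5-vinyldihydrofuran-2(3H)-one (both C3 epimers)
Conditions: c-Hex2BCl, Et3N, Et2O, −78 °C; 15, −78 → −20 °C; MeOH, pH 7 buffer, 30% H2O2, 0 °C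
Reagents that add atoms: none
Why: Boron-mediated aldol addition, in which the methyl ketone is enolised at the methyl group (C2) and not at the silyloxy methine, and adds 1,2 to methacrolein to form C2–C3; the C3 configuration is left uncontrolled because this centre is removed in step 15.

Step 10
Reactants: 16 aldol adduct
Product: 17 (4S,5R)-4-[(1S)-1-(tert-butyldimethylsilyloxy)-4-methoxy-5-methyl-2-oxohex-5-en-1-yl]-5-vinyldihydrofuran-2(3H)-one (C3 epimers)
Conditions: Me3OBF4, 1,8-bis(dimethylamino)naphthalene, 4 Å MS, CH2Cl2, 0 → 23 °C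
Reagents that add atoms: trimethyloxonium tetrafluoroborate C[O+](C)C.F[B-](F)(F)F
Why: O-Methylation with Meerwein's salt and proton sponge avoids the base or acid that would cause retro-aldol or dehydration of the β-hydroxy ketone, and the small, poorly leaving methoxy group is chosen so that the β-oxygen survives enamine formation.

Step 11
Reactants: 17 keto diene
Product: 18 cyclooctenone (3aS,4S,9aR,8Z)-4-(tert-butyldimethylsilyloxy)-7-methoxy-8-methyl-3a,4,6,7-tetrahydrocycloocta[b]furan-2,5(3H,9aH)-dione (trans-fused lactone; C3 epimers)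
Conditions: second-generation Grubbs catalyst (H2IMes)(PCy3)Cl2Ru=CHPh (10 mol %), toluene (2 mM), 80 °C, argon sparge
Reagents that add atoms: none
Why: Ring-closing metathesis between the C5 vinyl and C4 isopropenyl groups closes the eight-membered ring with loss of ethene; the ring size enforces the cis C4=C5 geometry, and the trans-fused lactone and the sp2 C9 should pre-organise the chain.

Step 12
Reactants: 18 cyclooctenone; 19 pyrrolidine
Product: 20 pyrrolidine enamine of 18 with the enamine double bond C9=C2 (lactone-fused 1-pyrrolidinylcycloocta-1,4-diene; C3 methoxy, C8 silyloxy)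
Conditions: 19 (8 equiv), TiCl4 (0.55 equiv), toluene, −20 → 23 °C; filtration under argon; evaporation; used crude
Reagents that add atoms: none
Why: Titanium tetrachloride-mediated enamine condensation works for hindered ketones at low temperature without protic acid, and A(1,3) strain in pyrrolidine enamines should direct the double bond to the C2 methylene and away from the silyloxy-bearing C8 methine, which is then not epimerised.

Step 13
Reactants: 20 enamine; 21 methyl propiolate
Product: 23 methyl 3-methoxy-9-(pyrrolidin-1-yl)-8-(tert-butyldimethylsilyloxy)germacra-1,4,9-trien-12,6-olid-14-oate (ring-cis C9=C10, ring-trans C1=C2, cis C4=C5), via aminocyclobutene 22 (not isolated)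
Conditions: 21 (1.3 equiv), toluene, 0 → 23 °C, then 60 °C
Reagents that add atoms: none
Why: The enamine carbon C2 adds to the unsubstituted alkyne carbon of methyl propiolate (the future C1) and the allenolate carbon (C10) closes on the iminium carbon C9, a stepwise polar (2+2) cycloaddition that forms C1–C2 and C9–C10 in the cis-fused bicyclo[6.2.0] aminocyclobutene 22. The amino donor on C9 and the ester acceptor on C10 then ease thermal conrotatory 4π ring opening, which breaks the temporary C2–C9 bond and gives the 2-amino-1,3-diene ester 23. The closest known reaction type is the two-carbon ring enlargement of cyclic ketone enamines with propiolic and acetylenedicarboxylic esters. The four-membered ring closes by 4-exo-trig Mannich attack within the zwitterion, and the ten-membered ring is not closed end to end but arises by enlargement of the eight-membered ring. No stereocentre is created, since C2 and C9 both end trigonal, the two new alkene geometries follow from conrotation within the ring and are erased in step 15, and C6, C7 and C8 are untouched. The step needs bond formation at C2 and at the propiolate terminus, which the position of the enamine (fixed in step 12 by the C8 silyloxy group) and the polarity of the acetylenic ester secure, while the aprotic non-polar solvent disfavours proton transfer to an open Michael adduct.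

Step 14
Reactants: 23 dienamine ester
Product: 26 α-methylene lactone analogue of 23 (germacra-1,4,9,11(13)-tetraene), via Mannich base 24 (not isolated), via methiodide 25 (not isolated)
Conditions: LiN(SiMe3)2, THF, −78 °C; Eschenmoser's salt, −78 → −20 °C; then MeI, CH2Cl2–MeOH, 23 °C; then sat. aq. NaHCO3, CH2Cl2, 23 °C
Reagents that add atoms: dimethylmethylideneammonium iodide C=[N+](C)C.[I-]; iodomethane CI (methyl of intermediate 25 only)
Why: Lactone α-methylenation through a Mannich base (enolate aminomethylation, quaternisation, E1cB loss of trimethylamine), placed here because the lactone CH2 is the most acidic site while the C9 carbonyl is masked as a vinylogous carbamate and because no alkoxide next to the C8 silyl ether is then needed.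

Step 15
Reactants: 26 dienamine ester with α-methylene lactone
Product: 28 methyl 9-oxo-8-(tert-butyldimethylsilyloxy)germacra-1(10),2,4,11(13)-tetraen-12,6-olid-14-oate (1(10)E, 2Z, 4Z; all three ring alkenes ring-cis), via enol keto ester 27 (not isolated)
Conditions: 2 M aq. HCl–THF (1:5), 0 → 23 °C; extraction from the acidic phase
Reagents that add atoms: water O
Why: Acid hydrolysis of the vinylogous carbamate (C-protonation at C10, hydration of the C9 iminium, loss of pyrrolidinium) gives enol keto ester 27, whose doubly allylic C3 methoxy group then ionises with enol assistance to the O-protonated trienone (a vinylogous E1 loss of methanol), and under these reversible conditions the ring is expected to settle in the least strained all ring-cis triene.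

Step 16
Reactants: 28 trienone
Product: 29 methyl 9-hydroxy-8-(tert-butyldimethylsilyloxy)germacra-1(10),2,4,11(13)-tetraen-12,6-olid-14-oate (9-OH cis to 8-O)
Conditions: NaBH4, CeCl3·7H2O, MeOH–THF, −78 °C
Reagents that add atoms: none
Why: Luche reduction gives 1,2-addition at the C9 ketone and spares the alkylidene ester and the α-methylene lactone, hydride adding anti to the C8–O bond (polar Felkin–Anh, non-chelating silyl ether), which should set C9 cis to the C8 oxygen.

Step 17
Reactants: 29 allylic alcohol
Product: 30 9-acetate of 29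
Conditions: Ac2O, pyridine, DMAP (cat.), CH2Cl2, 0 °C
Reagents that add atoms: acetic anhydride CC(=O)OC(C)=O
Why: DMAP-catalysed acetylation of the secondary allylic alcohol, done before any oxirane is present so that no C9 alkoxide can open an epoxide.

Step 18
Reactants: 30 triene acetate
Product: 31 4,5-epoxide of 30 (oxirane oxygen trans to the lactone oxygen; germacra-1(10),2,11(13)-triene)
Conditions: mCPBA (1.05 equiv), NaHCO3, CH2Cl2, −20 → 0 °C
Reagents that add atoms: 3-chloroperbenzoic acid OOC(=O)c1cccc(Cl)c1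
Why: Prilezhaev epoxidation with one equivalent of peracid should take the most electron-rich alkene, the trisubstituted C4=C5 at the far end of the trienoate, on its peripheral face anti to C7 in the A(1,3)-minimised conformer with H6 in the alkene plane, which places the oxirane oxygen trans to the lactone oxygen and also removes the hexatriene that could electrocyclise.

Step 19
Reactants: 31 silyl ether
Product: 32 8-alcohol (9-acetoxy-8-hydroxy-4,5-epoxide)
Conditions: HF·pyridine, pyridine, THF, 0 → 23 °C
Reagents that add atoms: none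
Why: Buffered hydrogen fluoride–pyridine cleaves the secondary silyl ether under mildly acidic conditions, under which neither acetyl migration from O9 to O8 nor translactonisation is expected.

Step 20
Reactants: 33 methyl angelate
Product: 34 (Z)-2-methylbut-2-en-1-ol
Conditions: i-Bu2AlH, CH2Cl2, −78 °C; Rochelle salt
Reagents that add atoms: none
Why: 1,2-Reduction of the conjugated ester by the aluminium hydride gives the allylic alcohol without isomerising the Z double bond.

Step 21
Reactants: 34 allylic alcohol
Product: 35 [(2R,3S)-2,3-dimethyloxiran-2-yl]methanol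
Conditions: Ti(OiPr)4 (cat.), D-(−)-diethyl tartrate (cat.), t-BuOOH, 4 Å MS, CH2Cl2, −20 °C
Reagents that add atoms: tert-butyl hydroperoxide CC(C)(C)OO
Why: Sharpless asymmetric epoxidation, in which D-(−)-tartrate should deliver oxygen to the face that gives the (2R,3S)-epoxy alcohol (the same facial sense as for other Z-allylic alcohols with this tartrate), setting both side-chain centres.

Step 22
Reactants: 35 epoxy alcohol
Product: 36 (2S,3S)-2,3-dimethyloxirane-2-carboxylic acid
Conditions: RuCl3·xH2O (cat.), NaIO4, CCl4–MeCN–H2O, 23 °C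
Reagents that add atoms: sodium periodate [Na+].[O-]I(=O)(=O)=O; water O
Why: Ruthenium tetroxide-catalysed oxidation takes the primary alcohol to the acid without touching the oxirane, the C2 descriptor changing from R to S only through the priority change.

Step 23
Reactants: 32 alcohol; 36 epoxy acid
Product: 38 8-[(2S,3S)-2,3-dimethyloxirane-2-carbonyloxy] ester (9-acetoxy-4,5-epoxygermacra-1(10),2,11(13)-triene), via mixed anhydride 37 (not isolated)
Conditions: 36, 2,4,6-trichlorobenzoyl chloride, Et3N, toluene, 23 °C; then 32, DMAP, 0 → 23 °C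
Reagents that add atoms: 2,4,6-trichlorobenzoyl chloride O=C(Cl)c1c(Cl)cc(Cl)cc1Cl (atoms of intermediate 37 only)
Why: Yamaguchi esterification through the mixed anhydride acylates the hindered C8 hydroxyl with the α,α-disubstituted acid, and fast DMAP-catalysed acyl transfer should outrun acetyl migration.

Step 24
Reactants: 38 diene diester
Product: 39 CNP0077535.3, (2R,3R,4R,5R,6S,7R,8S,9R,1(10)E)-9-acetoxy-8-[(2S,3S)-2,3-dimethyloxirane-2-carbonyloxy]-2,3:4,5-diepoxygermacra-1(10),11(13)-dien-12,6-olid-14-oic acid methyl ester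
Conditions: dimethyldioxirane (acetone solution), CH2Cl2, 0 → 23 °C
Reagents that add atoms: dimethyldioxirane CC1(C)OO1
Why: Neutral dioxirane epoxidation should attack the γ,δ-alkene C2=C3 in preference to the α,β-unsaturated ester and the α-methylene lactone, and approach anti to the existing 4,5-oxirane as in bis-epoxidation of cyclic 1,3-dienes, giving the trans-diepoxide of the target.

**Compound list**

1 | (S)-4-benzyl-2-oxazolidinone | O=C1N[C@@H](Cc2ccccc2)CO1 | starting material
2 | methyl 4-chloro-4-oxobutanoate | COC(=O)CCC(Cl)=O | starting material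
3 | methyl 4-[(4S)-4-benzyl-2-oxooxazolidin-3-yl]-4-oxobutanoate | COC(=O)CCC(=O)N1[C@@H](Cc2ccccc2)COC1=O | intermediate
4 | acrolein | C=CC=O | starting material
5 | methyl (3S,4R)-3-[(4S)-4-benzyl-2-oxooxazolidine-3-carbonyl]-4-hydroxyhex-5-enoate | C=C[C@@H](O)[C@H](CC(=O)OC)C(=O)N1[C@@H](Cc2ccccc2)COC1=O | intermediate
6 | (4S)-4-benzyl-3-[(2R,3S)-5-oxo-2-vinyltetrahydrofuran-3-carbonyl]oxazolidin-2-one | C=C[C@H]1OC(=O)C[C@@H]1C(=O)N2[C@@H](Cc3ccccc3)COC2=O | intermediate
7 | (2R,3S)-5-oxo-2-vinyltetrahydrofuran-3-carboxylic acid | C=C[C@H]1OC(=O)C[C@@H]1C(O)=O | intermediate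
8 | (2R,3S)-N-methoxy-N-methyl-5-oxo-2-vinyltetrahydrofuran-3-carboxamide | C=C[C@H]1OC(=O)C[C@@H]1C(=O)N(C)OC | intermediate
9 | ethynyltrimethylsilane | C#C[Si](C)(C)C | starting material
10 | (4S,5R)-4-[3-(trimethylsilyl)prop-2-ynoyl]-5-vinyldihydrofuran-2(3H)-one | C=C[C@H]1OC(=O)C[C@@H]1C(=O)C#C[Si](C)(C)C | intermediate
11 | (4R,5R)-4-[(1S)-1-hydroxy-3-(trimethylsilyl)prop-2-yn-1-yl]-5-vinyldihydrofuran-2(3H)-one | C=C[C@H]1OC(=O)C[C@@H]1[C@H](O)C#C[Si](C)(C)C | intermediate
12 | (4S,5R)-4-[(1S)-1-(tert-butyldimethylsilyloxy)-3-(trimethylsilyl)prop-2-yn-1-yl]-5-vinyldihydrofuran-2(3H)-one | C=C[C@H]1OC(=O)C[C@@H]1[C@H](O[Si](C)(C)C(C)(C)C)C#C[Si](C)(C)C | intermediate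
13 | (4S,5R)-4-[(1S)-1-(tert-butyldimethylsilyloxy)prop-2-yn-1-yl]-5-vinyldihydrofuran-2(3H)-one | C=C[C@H]1OC(=O)C[C@@H]1[C@H](O[Si](C)(C)C(C)(C)C)C#C | intermediate
14 | (4S,5R)-4-[(1S)-1-(tert-butyldimethylsilyloxy)-2-oxopropyl]-5-vinyldihydrofuran-2(3H)-one | C=C[C@H]1OC(=O)C[C@@H]1[C@H](O[Si](C)(C)C(C)(C)C)C(C)=O | intermediate
15 | methacrolein | C=C(C)C=O | starting material
16 | (4S,5R)-4-[(1S)-1-(tert-butyldimethylsilyloxy)-4-hydroxy-5-methyl-2-oxohex-5-en-1-yl]-5-vinyldihydrofuran-2(3H)-one, C3 epimers | C=C(C)C(O)CC(=O)[C@@H](O[Si](C)(C)C(C)(C)C)[C@H]1CC(=O)O[C@@H]1C=C | intermediate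
17 | (4S,5R)-4-[(1S)-1-(tert-butyldimethylsilyloxy)-4-methoxy-5-methyl-2-oxohex-5-en-1-yl]-5-vinyldihydrofuran-2(3H)-one, C3 epimers | C=C(C)C(OC)CC(=O)[C@@H](O[Si](C)(C)C(C)(C)C)[C@H]1CC(=O)O[C@@H]1C=C | intermediate
18 | (3aS,4S,9aR,8Z)-4-(tert-butyldimethylsilyloxy)-7-methoxy-8-methyl-3a,4,6,7-tetrahydrocycloocta[b]furan-2,5(3H,9aH)-dione, C3 epimers | O=C1CC(OC)/C(C)=C\[C@H]2OC(=O)C[C@@H]2[C@@H]1O[Si](C)(C)C(C)(C)C | intermediate
19 | pyrrolidine | C1CCNC1 | starting material
20 | pyrrolidine enamine of 18 (C9=C2) | N1(CCCC1)/C2=C/C(OC)/C(C)=C\[C@H]3OC(=O)C[C@@H]3[C@@H]2O[Si](C)(C)C(C)(C)C | intermediate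
21 | methyl propiolate | C#CC(=O)OC | starting material
22 | cis-fused bicyclo[6.2.0] aminocyclobutene ester (C9 pyrrolidinyl, C10 ester, C10=C1) | COC(=O)C1=CC2C(OC)/C(C)=C\[C@H]3OC(=O)C[C@@H]3[C@H](O[Si](C)(C)C(C)(C)C)C12N1CCCC1 | intermediate
23 | methyl 3-methoxy-9-(pyrrolidin-1-yl)-8-(tert-butyldimethylsilyloxy)germacra-1E,4Z,9Z-trien-12,6-olid-14-oate | N1(CCCC1)/C2=C(C(=O)OC)/C=C/C(OC)/C(C)=C\[C@H]3OC(=O)C[C@@H]3[C@@H]2O[Si](C)(C)C(C)(C)C | intermediate
24 | 11-(dimethylaminomethyl) derivative of 23 (Mannich base, C11 epimers) | N1(CCCC1)/C2=C(C(=O)OC)/C=C/C(OC)/C(C)=C\[C@H]3OC(=O)C(CN(C)C)[C@@H]3[C@@H]2O[Si](C)(C)C(C)(C)C | intermediate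
25 | trimethylammonium iodide of 24 | N1(CCCC1)/C2=C(C(=O)OC)/C=C/C(OC)/C(C)=C\[C@H]3OC(=O)C(C[N+](C)(C)C)[C@@H]3[C@@H]2O[Si](C)(C)C(C)(C)C.[I-] | intermediate
26 | 11(13)-methylene derivative of 23 | N1(CCCC1)/C2=C(C(=O)OC)/C=C/C(OC)/C(C)=C\[C@H]3OC(=O)C(=C)[C@@H]3[C@@H]2O[Si](C)(C)C(C)(C)C | intermediate
27 | methyl 9-hydroxy-3-methoxy-8-(tert-butyldimethylsilyloxy)germacra-1E,4Z,9,11(13)-tetraen-12,6-olid-14-oate (enol of the keto ester) | O/C1=C(C(=O)OC)/C=C/C(OC)/C(C)=C\[C@H]2OC(=O)C(=C)[C@@H]2[C@@H]1O[Si](C)(C)C(C)(C)C | intermediate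
28 | methyl 9-oxo-8-(tert-butyldimethylsilyloxy)germacra-1(10)E,2Z,4Z,11(13)-tetraen-12,6-olid-14-oate | O=C1/C(C(=O)OC)=C\C=C/C(C)=C\[C@H]2OC(=O)C(=C)[C@@H]2[C@@H]1O[Si](C)(C)C(C)(C)C | intermediate
29 | methyl 9-hydroxy-8-(tert-butyldimethylsilyloxy)germacra-1(10),2,4,11(13)-tetraen-12,6-olid-14-oate (8,9-cis) | O[C@@H]1/C(C(=O)OC)=C\C=C/C(C)=C\[C@H]2OC(=O)C(=C)[C@@H]2[C@@H]1O[Si](C)(C)C(C)(C)C | intermediate
30 | 9-acetate of 29 | CC(=O)O[C@@H]1/C(C(=O)OC)=C\C=C/C(C)=C\[C@H]2OC(=O)C(=C)[C@@H]2[C@@H]1O[Si](C)(C)C(C)(C)C | intermediate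
31 | methyl 9-acetoxy-4,5-epoxy-8-(tert-butyldimethylsilyloxy)germacra-1(10),2,11(13)-trien-12,6-olid-14-oate | CC(=O)O[C@@H]1/C(C(=O)OC)=C\C=C/[C@]3(C)O[C@@H]3[C@H]2OC(=O)C(=C)[C@@H]2[C@@H]1O[Si](C)(C)C(C)(C)C | intermediate
32 | methyl 9-acetoxy-4,5-epoxy-8-hydroxygermacra-1(10),2,11(13)-trien-12,6-olid-14-oate | CC(=O)O[C@@H]1/C(C(=O)OC)=C\C=C/[C@]3(C)O[C@@H]3[C@H]2OC(=O)C(=C)[C@@H]2[C@@H]1O | intermediate
33 | methyl angelate, methyl (Z)-2-methylbut-2-enoate | C/C=C(/C)C(=O)OC | starting material
34 | (Z)-2-methylbut-2-en-1-ol | C/C=C(/C)CO | intermediate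
35 | [(2R,3S)-2,3-dimethyloxiran-2-yl]methanol | OC[C@@]1(C)O[C@H]1C | intermediate
36 | (2S,3S)-2,3-dimethyloxirane-2-carboxylic acid | OC(=O)[C@@]1(C)O[C@H]1C | intermediate
37 | (2S,3S)-2,3-dimethyloxirane-2-carboxylic 2,4,6-trichlorobenzoic anhydride | O=C(OC(=O)[C@@]1(C)O[C@H]1C)c1c(Cl)cc(Cl)cc1Cl | intermediate
38 | methyl 9-acetoxy-8-[(2S,3S)-2,3-dimethyloxirane-2-carbonyloxy]-4,5-epoxygermacra-1(10),2,11(13)-trien-12,6-olid-14-oate | CC(=O)O[C@@H]1/C(C(=O)OC)=C\C=C/[C@]3(C)O[C@@H]3[C@H]2OC(=O)C(=C)[C@@H]2[C@@H]1OC(=O)[C@@]4(C)O[C@H]4C | intermediate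
39 | CNP0077535.3 | C=C1C(=O)O[C@H]2[C@H]1[C@H](OC(=O)[C@@]1(C)O[C@H]1C)[C@H](OC(C)=O)/C(C(=O)OC)=C\[C@H]1O[C@H]1[C@]1(C)O[C@H]21 | target

**Step count and risks**

Total step count: 24. Longest linear sequence: 21 steps (steps 1–19, 23, 24); steps 20–22 make the side-chain acid.

Steps most likely to fail:

1. Step 13 (with the enamine it depends on from step 12). What may go wrong: proton transfer within the zwitterion to an open-chain vinylogous adduct in place of ring closure, loss of methanol from the γ-methoxy enamine, or epimerisation at C8 while the enamine is made or handled. Fallback: set out from cyclooctenone 18 and avoid the amine altogether. Kinetic deprotonation at the C2 methylene (LiN(i-Pr)2, Me3SiCl, THF, −78 °C) should give the trimethylsilyl enol ether F1. Its acid-catalysed (2+2) cycloaddition with methyl propiolate (EtAlCl2 or Tf2NH, CH2Cl2, −78 °C, a known reaction of silyl enol ethers with propiolates) would give the silyloxycyclobutene ester F2. The lactone is then methylenated under the conditions of step 14, through the Mannich base F3 and the methiodide F4, to the α-methylene lactone cyclobutene F5. Buffered Bu4NF finally frees the cyclobutanolate, whose retro-aldol cleavage of C2–C9 gives a dienolate that expels the C3 methoxide, and the route is rejoined at trienone 28.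

2. Step 15. What may go wrong: incomplete loss of methanol, formation of ring-trans isomers at C10=C1 or C2=C3, 6π or oxa-6π electrocyclisation of the all-cis 9-oxo triene while it stands in acid, or partial loss of the C8 silyl group. Fallback: never form the trienone. From 26, buffered hydrolysis (AcOH–NaOAc, aq. THF, 0 °C) is stopped at the enol keto ester 27, which is isolated. NaBH4–CeCl3 reduction of its keto form at −78 °C would give the β-hydroxy ester F6 with C9 already sp3. Mild acid (camphorsulfonic acid, CH2Cl2, 0 °C) should then ionise the doubly allylic C3 ether, and loss of the acidic C10 proton from the pentadienyl cation gives the conjugated triene, rejoining the route at 29.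

3. Step 11. What may go wrong: failure of the ruthenium alkylidene to engage the hindered 1,1-disubstituted isopropenyl group, oligomerisation through the vinyl group, or alkene migration by ruthenium hydrides. Fallback: relay ring-closing metathesis from methyl ketone 14. The relay aldehyde (E)-4-(allyloxy)-2-methylbut-2-enal F7 (from allyl prenyl ether by SeO2/t-BuOOH oxidation) replaces methacrolein in the boron aldol of step 9 to give the aldol adduct F8, which is methylated as in step 10 to the methyl ether F9. With the same ruthenium catalyst the terminal allyl ether loads first, expels 2,5-dihydrofuran and places the alkylidene directly on C4, which then closes onto the C5 vinyl group to give cyclooctenone 18.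

Further compounds
F1 | step 13 | trimethylsilyl enol ether of 18 (C9=C2) | C[Si](C)(C)O/C1=C/C(OC)/C(C)=C\[C@H]2OC(=O)C[C@@H]2[C@@H]1O[Si](C)(C)C(C)(C)C
F2 | step 13 | cis-fused bicyclo[6.2.0] trimethylsilyloxycyclobutene ester | COC(=O)C1=CC2C(OC)/C(C)=C\[C@H]3OC(=O)C[C@@H]3[C@H](O[Si](C)(C)C(C)(C)C)C12O[Si](C)(C)C
F3 | step 13 | 11-(dimethylaminomethyl) derivative of F2 | COC(=O)C1=CC2C(OC)/C(C)=C\[C@H]3OC(=O)C(CN(C)C)[C@@H]3[C@H](O[Si](C)(C)C(C)(C)C)C12O[Si](C)(C)C
F4 | step 13 | trimethylammonium iodide of F3 | COC(=O)C1=CC2C(OC)/C(C)=C\[C@H]3OC(=O)C(C[N+](C)(C)C)[C@@H]3[C@H](O[Si](C)(C)C(C)(C)C)C12O[Si](C)(C)C.[I-]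
F5 | step 13 | 11(13)-methylene derivative of F2 | COC(=O)C1=CC2C(OC)/C(C)=C\[C@H]3OC(=O)C(=C)[C@@H]3[C@H](O[Si](C)(C)C(C)(C)C)C12O[Si](C)(C)C
F6 | step 15 | methyl 9-hydroxy-3-methoxy-8-(tert-butyldimethylsilyloxy)germacra-1E,4Z,11(13)-trien-12,6-olid-14-oate (C10 epimers) | O[C@@H]1C(C(=O)OC)/C=C/C(OC)/C(C)=C\[C@H]2OC(=O)C(=C)[C@@H]2[C@@H]1O[Si](C)(C)C(C)(C)C
F7 | step 11 | (E)-4-(allyloxy)-2-methylbut-2-enal | C=CCOC/C=C(\C)C=O
F8 | step 11 | aldol adduct of 14 with F7 (C3 epimers) | C=CCOC/C=C(\C)C(O)CC(=O)[C@@H](O[Si](C)(C)C(C)(C)C)[C@H]1CC(=O)O[C@@H]1C=C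
F9 | step 11 | methyl ether of F8 | C=CCOC/C=C(\C)C(OC)CC(=O)[C@@H](O[Si](C)(C)C(C)(C)C)[C@H]1CC(=O)O[C@@H]1C=C
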